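**Plan**

- Retrosynthesis: the benzyl ester of the free acid is cut last. Ring B (the orsellinate) is then opened at the ring bond C1'–C6' and at the ester C–O bond to O4 of ring A. Ring A (the heptyl resorcylate) is opened at the same two places, with benzyl alcohol in the role of the phenol. Both 3,5,7-triketo esters go back to diketo-dioxinones, and these to one dioxinone keto allyl ester plus octanoyl or acetyl chloride.
- Forward order: common keto ester; two diketo-dioxinones; ring A by acylketene capture with benzyl alcohol and aldol aromatization; inter-ring ester by capture of the second acylketene with the 4-OH of ring A; ring B by aldol aromatization on the assembled ester; hydrogenolysis.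
- Enabling feature: each benzene ring has the tetraketide pattern (carboxyl carbon on C1, oxygen on C2 and C4, alkyl on C6). The oxygen joining the rings is O4 of ring A, para to the carboxyl and the only phenol not hydrogen-bonded to it. The carboxyl carbon of ring B can therefore arrive as an acylketene carbon, and the ring bond C1'–C6' (carboxyl-bearing to methyl-bearing carbon) as an aldol bond.
- Stereochemistry: the target has no stereocentre and no configured double bond, so nothing has to be set.

Key step: step 8

Remark: the cyclic aldol intermediates of the two ring closures form as diastereomer mixtures and are written without stereodescriptors, since both centres vanish on aromatization; mono-allyl malonate is taken as a purchasable half-ester.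

**Route**

Step 1
Reactants: 1 mono-allyl malonate (3-(allyloxy)-3-oxopropanoic acid)
Product: 2 allyl 3-chloro-3-oxopropanoate (allyl malonyl chloride)
Conditions: (COCl)2, DMF (cat.), CH2Cl2, 0 °C to rt; concentrated and used crude
Reagents that add atoms: oxalyl chloride, O=C(Cl)C(=O)Cl
Why: DMF-catalysed (Vilsmeier-type) conversion of a carboxylic acid into its acid chloride should proceed cleanly because the allyl ester is inert and all by-products are volatile.

Step 2
Reactants: 3 2,2,6-trimethyl-4H-1,3-dioxin-4-one; 2 allyl 3-chloro-3-oxopropanoate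
Product: 5 allyl 4-(2,2-dimethyl-4-oxo-4H-1,3-dioxin-6-yl)-3-oxobutanoate, via lithium dienolate 4 (not isolated)
Conditions: 3, LiN(SiMe3)2 (both in about twofold excess), THF, −78 °C; then 2, −78 °C; dilute aq. HCl work-up
Reagents that add atoms: lithium bis(trimethylsilyl)amide, [Li+].C[Si](C)(C)[N-][Si](C)(C)C (supplies the lithium of intermediate 4; none of its atoms remain in 5)
Why: Vinylogous Claisen acylation of the dioxinone lithium dienolate at its 6-methylene carbon by an acid chloride is the standard entry to 6-(2-oxoalkyl)dioxinones, and the excess dienolate should absorb the acidic proton of the β-keto ester formed.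

Step 3
Reactants: 5 allyl 4-(2,2-dimethyl-4-oxo-4H-1,3-dioxin-6-yl)-3-oxobutanoate; 6 octanoyl chloride
Product: 7 allyl 2-[(2,2-dimethyl-4-oxo-4H-1,3-dioxin-6-yl)acetyl]-3-oxodecanoate
Conditions: MgCl2, pyridine, CH2Cl2, 0 °C to rt; used crude
Reagents that add atoms: none
Why: Soft enolization with MgCl2 and pyridine gives a magnesium chelate of the β-keto ester that should be C-acylated by the acid chloride at the carbon between ketone and allyl ester (magnesium-mediated C-acylation of a β-keto ester).

Step 4
Reactants: 7 allyl 2-[(2,2-dimethyl-4-oxo-4H-1,3-dioxin-6-yl)acetyl]-3-oxodecanoate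
Product: 8 6-(2,4-dioxoundecyl)-2,2-dimethyl-4H-1,3-dioxin-4-one
Conditions: Pd(PPh3)4 (cat.), morpholine, THF, 0 °C to rt
Reagents that add atoms: none
Why: Tsuji–Trost deallylation, in which zerovalent palladium ionizes the allyl ester and morpholine takes up the allyl fragment, frees a β-keto acid that should decarboxylate at room temperature, well below the temperature at which the dioxinone opens.

Step 5
Reactants: 8 6-(2,4-dioxoundecyl)-2,2-dimethyl-4H-1,3-dioxin-4-one; 9 benzyl alcohol
Product: 13 benzyl 6-heptyl-2,4-dihydroxybenzoate, via heptyl acylketene 10 (not isolated), via benzyl triketo ester 11 (not isolated), via cyclic aldol 12 (not isolated)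
Conditions: PhMe, 110 °C; then Cs2CO3, THF, 0 °C to rt; then HCl (1,4-dioxane), rt
Reagents that add atoms: none
Why: Retro-hetero-Diels–Alder loss of acetone gives an acylketene that benzyl alcohol traps, and the resulting 3,5,7-triketo ester should undergo the established base-mediated intramolecular aldol addition of C2 to C7 followed by acid-mediated loss of one water and tautomerization to the resorcylate (biomimetic aldol aromatization).

Step 6
Reactants: 5 allyl 4-(2,2-dimethyl-4-oxo-4H-1,3-dioxin-6-yl)-3-oxobutanoate; 14 acetyl chloride
Product: 15 allyl 2-acetyl-4-(2,2-dimethyl-4-oxo-4H-1,3-dioxin-6-yl)-3-oxobutanoate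
Conditions: MgCl2, pyridine, CH2Cl2, 0 °C to rt; used crude
Reagents that add atoms: none
Why: The same magnesium-mediated C-acylation of the β-keto ester as in step 3 should apply with only the acid chloride changed.

Step 7
Reactants: 15 allyl 2-acetyl-4-(2,2-dimethyl-4-oxo-4H-1,3-dioxin-6-yl)-3-oxobutanoate
Product: 16 6-(2,4-dioxopentyl)-2,2-dimethyl-4H-1,3-dioxin-4-one
Conditions: Pd(PPh3)4 (cat.), morpholine, THF, 0 °C to rt
Reagents that add atoms: none
Why: Tsuji–Trost deallylation with morpholine as allyl acceptor, followed by spontaneous decarboxylation of the β-keto acid, should give the methyl diketo-dioxinone as in step 4.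

Step 8
Reactants: 13 benzyl 6-heptyl-2,4-dihydroxybenzoate; 16 6-(2,4-dioxopentyl)-2,2-dimethyl-4H-1,3-dioxin-4-one
Product: 20 benzyl 4-[(2,4-dihydroxy-6-methylbenzoyl)oxy]-2-heptyl-6-hydroxybenzoate, via methyl acylketene 17 (not isolated), via aryl triketo ester 18 (not isolated), via cyclic aldol 19 (not isolated)
Conditions: 16 added slowly to 13 (1.2 equiv), PhMe, 110 °C; then Cs2CO3, THF, 0 °C; then HCl (1,4-dioxane), 0 °C to rt
Reagents that add atoms: none
Why: Proposed new method: heating 16 expels acetone by a retro-hetero-Diels–Alder reaction to give acylketene 17, whose ketene carbon is captured by the free 4-OH of 13 to give the aryl triketo ester 18; Cs2CO3 then forms the C2 carbanion (between the ester and the C3 ketone), which adds to the C7 methyl ketone to give the cyclic aldol 19, and HCl removes one molecule of water so that the enedione tautomerizes to the resorcinol ring of 20. The closest known reaction type is the thermolysis of diketo-dioxinones in the presence of alcohols followed by base-then-acid aldol aromatization to resorcylate esters, joined to the known O-acylation of phenols by dioxinone-derived acylketenes; what is untested is carrying an aryl rather than an alkyl triketo ester through the aromatization. Ring B is the only ring closed, by a 6-exo-trig aldol (enolexo with respect to the ester enolate) of C2 onto C7, the sole closure of a doubly activated methylene that gives a six-membered carbocycle without expelling the aryloxide. The two stereocentres of 19 are transient and are erased on aromatization, so no stereocontrol is required. Site selectivity for the 4-OH over the 2-OH of 13 rests on the 2-OH being locked in a hydrogen bond to the adjacent benzyl ester carbonyl and crowded by it. Selectivity for C–C aldol closure over O-lactonization to a pyranone or Claisen closure of C6 onto C1, both of which would eject the phenol, rests on the alcohol-free, low-temperature base step, on the 2-phenoxide formed under Cs2CO3 making the ring A aryloxide a poorer leaving group, and on slow addition of 16 to an excess of 13 so that ketene capture outruns ketene self-reaction.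

Step 9
Reactants: 20 benzyl 4-[(2,4-dihydroxy-6-methylbenzoyl)oxy]-2-heptyl-6-hydroxybenzoate
Product: 21 4-[(2,4-dihydroxy-6-methylbenzoyl)oxy]-2-heptyl-6-hydroxybenzoic acid
Conditions: H2 (1 atm), Pd/C (palladium on carbon), EtOAc, rt
Reagents that add atoms: none
Why: Catalytic hydrogenolysis of the benzyl ester under neutral conditions should free the acid without touching the aryl ester and without the heat, acid or base that would decarboxylate the resorcylic acid or cleave the depside.

**Compound list**

1 | mono-allyl malonate (3-(allyloxy)-3-oxopropanoic acid) | C=CCOC(=O)CC(=O)O | starting material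
2 | allyl 3-chloro-3-oxopropanoate | C=CCOC(=O)CC(=O)Cl | intermediate
3 | 2,2,6-trimethyl-4H-1,3-dioxin-4-one | CC1=CC(=O)OC(C)(C)O1 | starting material
4 | lithium dienolate of 3 (lithium 2,2-dimethyl-6-methylene-6H-1,3-dioxin-4-olate) | [Li+].C=C1C=C([O-])OC(C)(C)O1 | intermediate (not isolated)
5 | allyl 4-(2,2-dimethyl-4-oxo-4H-1,3-dioxin-6-yl)-3-oxobutanoate | C=CCOC(=O)CC(=O)CC1=CC(=O)OC(C)(C)O1 | intermediate
6 | octanoyl chloride | CCCCCCCC(=O)Cl | starting material
7 | allyl 2-[(2,2-dimethyl-4-oxo-4H-1,3-dioxin-6-yl)acetyl]-3-oxodecanoate | CCCCCCCC(=O)C(C(=O)OCC=C)C(=O)CC1=CC(=O)OC(C)(C)O1 | intermediate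
8 | 6-(2,4-dioxoundecyl)-2,2-dimethyl-4H-1,3-dioxin-4-one | CCCCCCCC(=O)CC(=O)CC1=CC(=O)OC(C)(C)O1 | intermediate
9 | benzyl alcohol | OCc1ccccc1 | starting material
10 | heptyl acylketene (tetradec-1-ene-1,3,5,7-tetrone) | CCCCCCCC(=O)CC(=O)CC(=O)C=C=O | intermediate (not isolated)
11 | benzyl 3,5,7-trioxotetradecanoate | CCCCCCCC(=O)CC(=O)CC(=O)CC(=O)OCc1ccccc1 | intermediate (not isolated)
12 | benzyl 2-heptyl-2-hydroxy-4,6-dioxocyclohexane-1-carboxylate (cyclic aldol, diastereomer mixture) | CCCCCCCC1(O)CC(=O)CC(=O)C1C(=O)OCc1ccccc1 | intermediate (not isolated)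
13 | benzyl 6-heptyl-2,4-dihydroxybenzoate | CCCCCCCc1cc(O)cc(O)c1C(=O)OCc1ccccc1 | intermediate
14 | acetyl chloride | CC(=O)Cl | starting material
15 | allyl 2-acetyl-4-(2,2-dimethyl-4-oxo-4H-1,3-dioxin-6-yl)-3-oxobutanoate | CC(=O)C(C(=O)OCC=C)C(=O)CC1=CC(=O)OC(C)(C)O1 | intermediate
16 | 6-(2,4-dioxopentyl)-2,2-dimethyl-4H-1,3-dioxin-4-one | CC(=O)CC(=O)CC1=CC(=O)OC(C)(C)O1 | intermediate
17 | methyl acylketene (oct-1-ene-1,3,5,7-tetrone) | CC(=O)CC(=O)CC(=O)C=C=O | intermediate (not isolated)
18 | benzyl 2-heptyl-6-hydroxy-4-[(3,5,7-trioxooctanoyl)oxy]benzoate | CC(=O)CC(=O)CC(=O)CC(=O)Oc1cc(O)c(C(=O)OCc2ccccc2)c(CCCCCCC)c1 | intermediate (not isolated)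
19 | benzyl 2-heptyl-6-hydroxy-4-[(2-hydroxy-2-methyl-4,6-dioxocyclohexane-1-carbonyl)oxy]benzoate (cyclic aldol, diastereomer mixture) | CC1(O)CC(=O)CC(=O)C1C(=O)Oc1cc(O)c(C(=O)OCc2ccccc2)c(CCCCCCC)c1 | intermediate (not isolated)
20 | benzyl 4-[(2,4-dihydroxy-6-methylbenzoyl)oxy]-2-heptyl-6-hydroxybenzoate | CCCCCCCc1cc(OC(=O)c2c(C)cc(O)cc2O)cc(O)c1C(=O)OCc1ccccc1 | intermediate
21 | 4-[(2,4-dihydroxy-6-methylbenzoyl)oxy]-2-heptyl-6-hydroxybenzoic acid (CNP0227363.0) | CCCCCCCc1cc(OC(=O)c2c(C)cc(O)cc2O)cc(O)c1C(=O)O | target

**Step count and risks**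

Total step count: 9. Longest linear sequence: 7 steps (steps 1, 2, 3, 4, 5, 8, 9).

Steps most likely to fail:

1. Step 8. The acylketene may be lost to intramolecular O-acylation (pyranone formation) or dimerization before the weakly nucleophilic phenol captures it. Under base the aryl triketo ester may also eject the aryloxide by lactonization or Claisen closure instead of closing the carbocycle. The fallback uses known depside chemistry, sets out from 13 and comes back to the route at 21. Purchased methyl orsellinate would be O-benzylated (BnBr, K2CO3, DMF) to methyl 2,4-bis(benzyloxy)-6-methylbenzoate F1. Saponification (KOH, aq. DMSO, heat) would give 2,4-bis(benzyloxy)-6-methylbenzoic acid F2. Esterification of the 4-OH of 13 through the mixed trifluoroacetic anhydride of F2 (trifluoroacetic anhydride, toluene, rt) would give benzyl 4-{[2,4-bis(benzyloxy)-6-methylbenzoyl]oxy}-2-heptyl-6-hydroxybenzoate F3. Hydrogenolysis of all three benzyl groups (H2, Pd/C, EtOAc) should then deliver 21 directly.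

2. Step 2. The enolizable malonyl chloride may protonate the dienolate (ketene formation and self-condensation of the acid chloride), and O-acylation may compete with C-acylation. The fallback reverses the polarity of the Claisen step, sets out from 3 and 1 and comes back at 5. The dienolate of 3 would be carboxylated with CO2 to (2,2-dimethyl-4-oxo-4H-1,3-dioxin-6-yl)acetic acid F4. Carbonyldiimidazole would activate it as 6-[2-(1H-imidazol-1-yl)-2-oxoethyl]-2,2-dimethyl-4H-1,3-dioxin-4-one F5. A decarboxylative Masamune–Brooks Claisen condensation of F5 with 1 under MgCl2 and Et3N should then give 5.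

3. Step 7. During deallylation the acetyl group may be lost by retro-Claisen attack of morpholine, or the allyl fragment may be transferred to carbon (decarboxylative allylation) instead of to the amine. The fallback avoids the allyl ester altogether, bypasses steps 6 and 7, sets out from 3 and 14 and comes back at 16. The dienolate of 3 would be acylated with 14 to 2,2-dimethyl-6-(2-oxopropyl)-4H-1,3-dioxin-4-one F6. Its dianion (LiN(iPr)2, 2 equiv, THF, −78 °C) would be acylated at the terminal methyl carbon with N-methoxy-N-methylacetamide to give 16.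

**Further compounds**

F1 | step 8 | methyl 2,4-bis(benzyloxy)-6-methylbenzoate | COC(=O)c1c(C)cc(OCc2ccccc2)cc1OCc1ccccc1
F2 | step 8 | 2,4-bis(benzyloxy)-6-methylbenzoic acid | OC(=O)c1c(C)cc(OCc2ccccc2)cc1OCc1ccccc1
F3 | step 8 | benzyl 4-{[2,4-bis(benzyloxy)-6-methylbenzoyl]oxy}-2-heptyl-6-hydroxybenzoate | CCCCCCCc1cc(OC(=O)c2c(C)cc(OCc3ccccc3)cc2OCc2ccccc2)cc(O)c1C(=O)OCc1ccccc1
F4 | step 2 | (2,2-dimethyl-4-oxo-4H-1,3-dioxin-6-yl)acetic acid | OC(=O)CC1=CC(=O)OC(C)(C)O1
F5 | step 2 | 6-[2-(1H-imidazol-1-yl)-2-oxoethyl]-2,2-dimethyl-4H-1,3-dioxin-4-one | O=C(CC1=CC(=O)OC(C)(C)O1)n1ccnc1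
F6 | step 7 | 2,2-dimethyl-6-(2-oxopropyl)-4H-1,3-dioxin-4-one | CC(=O)CC1=CC(=O)OC(C)(C)O1
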